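(The runs come from a simulation with constants of no real substance.)

- In the first 0.500 min of the runs, left-handed product outruns right-handed product. Pooled, the readings up to then give a ratio of 3.28: this is the selectivity factor s, the left-hand coupling rate over the right-hand one at equal substrates.
- Both coupling rates carry [coupling partner], so it cancels: product forms in the ratio s[left-handed substrate]/[right-handed substrate].

| flask | left-handed substrate | right-handed substrate | coupling partner | racemization catalyst | remark | time |
|---|---|---|---|---|---|---|
| east | 20 mM | 20 mM | 40 mM | 1.3 mM | the very flask that is asked about, followed so far |  |
| north-west | 20 mM | 20 mM | 40 mM | 0.87 mM | run made earlier |  |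
| flask | 20 mM | 20 mM | 40.0 mM | 1.3 mM |  | 15 min |

- east (time / min: left-handed product / %, right-handed product / %, left-handed substrate / %): 0.200: 5.9, 1.6, 42.0; 0.500: 15.4, 4.3, 34.3; 1.33: 28.1, 11.9, 23.9; 2.50: 36.8, 15.5, 13.9
- north-west (time / min: left-handed product / %, right-handed product / %, left-handed substrate / %): 0.500: 15.1, 5.2, 36.8; 1.00: 22.5, 9.8, 25.9; 2.50: 37.5, 18.2, 13.2; 6.00: 45.8, 25.9, 6.2

(each reading ± 1 percentage point)

- coupling partner is single-handed; left-handed substrate and right-handed substrate are mirror images of each other, charged as a racemate, each of them at the stated concentration
- what was read earlier has a scatter of 1 percentage point, one standard deviation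
- an excess is the difference of the two amounts in percent of their sum
- an excess is below zero if the other one leads
- the handed part of coupling partner does not stay in what it makes, so the products of the two hands are mirror images too

* left-handed product and right-handed product together, in percent of the left-handed substrate and right-handed substrate charged together, at 15 min
* excess of left-handed product over right-handed product in the product at 15 min
* whether the exchange between left-handed substrate and right-handed substrate keeps pace with the reaction: how far the product's excess at 15 min gets from its value without exchange to its value with instant exchange (above 80% keeps pace, below 20% hardly takes part, else lags behind)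

- The curve starts with new product at an excess of 53.3%.
- Its landmark is where the ratio crosses one. Taking right-handed substrate from the balance, the north-west run gives 1.39 at 2.50 min and 0.920 at 6.00 min.
- Past that crossing, right-handed product forms faster than left-handed, so the gap between the products, read at 20 percentage points at 6.00 min, should shrink.
- The partner charge equals both substrates together, so [coupling partner] tracks what remains, and in the north-west run the reciprocal of the remainder climbs along a bending line, at 0.503 min⁻¹ up to 2.50 min, then at 0.365 min⁻¹ up to 6.00 min.
- Carrying that last slope on to 15 min, though it may fall further, gives us a rough 85.3% for y, and the read gap over it puts the excess near 23.3% before any shrinking.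
- The forecast gave 84%, 25% and lags behind: “borderline, lags behind”. Its excess lies above our estimate.
- The flask gives 85.1%, 19.4%, and exchange that hardly takes part, 10% of the way.

    coupling partner + left-handed substrate → left-handed product (k = 0.340 L mol⁻¹ s⁻¹)
    coupling partner + right-handed substrate → right-handed product (k = 0.110 L mol⁻¹ s⁻¹)
    left-handed substrate + racemization catalyst ⇌ right-handed substrate + racemization catalyst, rate k3*[racemization catalyst]*[left-handed substrate] forward; the back reaction follows from the equilibrium constant (k = 3.40 L mol⁻¹ s⁻¹)
    2 racemization catalyst ⇌ resting dimer, settled at all times (K = 72000 L mol⁻¹)
    2 racemization catalyst → spent catalyst (k = 150 L mol⁻¹ s⁻¹)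

- At 15.0 min the flask holds 1.93% left-handed and 12.9% right-handed substrate, so s gives a ratio of 0.489, past the crossing. The neighbour flask charged with 16 mM of coupling partner keeps 0.743% of it, and its 24.0% and 36.3% give 2.16, short of the crossing. That neighbour stands at y 39.7% with an excess of 42.0%.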